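Compound numbers 1–19 are those of the list after the steps; 19 is the target. The cyclohexene ring of 19 is numbered C1(CH3)=C2H–C3H(benzofuranyl)–C4H(aroyl)–C5H(dihydroxyphenyl)–C6H2.

## The problem

Target 19 is a 1-methylcyclohexene whose three contiguous stereocentres carry three different arene units: C3 is bonded to C5 of a 2-(3,5-dihydroxyphenyl)-6-hydroxybenzofuran, C4 to the carbonyl of a 2,4-dihydroxy-3-prenylbenzoyl group, and C5 to a 2,4-dihydroxyphenyl ring. All three substituents are mutually trans, with absolute configuration 3R,4R,5S. The C4/C5 trans pair can be inherited from an E alkene, but the C3/C4 trans relation cannot be repaired afterwards: only C4 (α to the ketone) can be epimerised, and inverting it in a 3,4-cis isomer would make C4/C5 cis. The C3/C4 relation and the absolute sense therefore have to be fixed together in the event that builds the ring, which must also place the methyl group 1,4 to the acyl group and the benzofuran on the carbon next to it. The molecule has seven free phenols, a prenyl group flanked by two of them (acid closes it to a chroman), a ketone flanked by ortho-hydroxyaryl groups on C3 and C5 (acid gives cyclic ketals) and an electron-rich arylbenzofuran, so the last stage must run near neutrality and should not be a global deprotection. The feature that opens the route is that the cyclohexene ring is a [4+2] retron made of two ortho-prenylphenols. C6–C1(CH3)=C2–C3 with its methyl is a five-carbon isoprenoid unit attached through C3 to benzofuran C5, ortho to the 6-OH, that is, a prenyl group short of two hydrogens. C4–C5 with their carbonyl and aryl group are the α- and β-carbons of an (E)-2′-hydroxychalcone whose ring A still carries an intact prenyl group.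

## Retrosynthesis

Cutting C3–C4 and C5–C6 of 19 in the retro-[4+2] sense gives chalcone 10 (morachalcone A) and diene 18. This cut removes the ring and all three stereocentres at once and divides C39 into C20 + C19. Cuts of single bonds (C3–aryl, ketone–aryl) would leave the stereotriad to be built by other means. The forward reaction must be exo-selective, enantioselective and tolerant of seven free phenols, which is asked of an exo-selective Diels–Alderase and not of a small Lewis acid.

Diene 18 is not prepared as such. Adding two hydrogens across its C1″/C4″ positions gives the prenylarene 17 (moracin N), a stable phenol. The forward reaction is dehydrogenation by a flavin-dependent oxidase in the same vessel as the cycloaddition. This avoids handling 18, which is prone to oxa-6π-electrocyclisation (through its o-quinone methide tautomer) and to polymerisation and would otherwise require protected phenols. Both partners of the key step are thus ortho-prenylphenols of about half the size of 19.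

Chalcone 10 is cut at Cα=Cβ (Claisen–Schmidt) into acetophenone 6 and aldehyde 8, with the tetra-MOM chalcone 9 between them. This is the shortest cut, and it needs only that all four phenols be masked against the base and released under mild acid.

Acetophenone 6 is cut at its aryl–acetyl and aryl–prenyl bonds back to resorcinol bis-MOM ether 2, via 4 and the aryllithiums 3 and 5. Two successive directed ortho-metalations place the prenyl group between the two oxygens and then the acetyl group at C4, so the 1,2,3,4-substitution pattern needs no separation of isomers. Ether 2 comes from resorcinol 1, and aldehyde 8 from 2,4-dihydroxybenzaldehyde 7.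

Moracin N 17 is cut at the C5–prenyl bond to bromide 16 (Suzuki–Miyaura prenylation), and 16 comes from its dimethyl ether 15. The furan ring of 15 is opened at O1–C2 and C3–C3a to give iodophenol 12 and alkyne 13 (Sonogashira coupling and cyclisation through 14). Compound 12 comes from 4-bromoresorcinol 11 by iodination. The iodine and bromine of 12 separate the two C–C couplings, and the methyl ethers are removed before the acid-sensitive prenyl group arrives.

## Roads not taken

Alternative 1: The same two ring bonds (C3–C4, C5–C6), closed in a flask by a thermal or Lewis-acid-promoted Diels–Alder reaction of protected partners. This is the most obvious route. The chalcone would be used as its triacetate A1 (ketone-ortho OH free for chelation) and the diene as its triacetate A2, with a stoichiometric chiral boron–biaryldiol promoter, to give hexaacetate A3, followed by six-fold deacetylation. The intrinsic preference of this cycloaddition, where there is one, is for the ketone-endo (3,4-cis) adduct, which cannot be epimerised to A3. The route also needs a stoichiometric chiral promoter, six acyl groups put on and taken off, a separately made and labile diene, and a final basic deprotection of the adduct. The chosen plan uses the two unprotected phenols and lets the enzyme pocket decide exo against endo.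

Alternative 2: Cut the ketone C(=O)–aryl bond first, then the ring. Aryllithium 5 would acylate the all-trans Weinreb amide A4, and A4 would come from an auxiliary- or catalyst-controlled [4+2] reaction of a cinnamic acid derivative with a protected diene. Lewis-acid-bound E-cinnamoyl dienophiles react through the carbonyl-endo transition state, giving the 3,4-cis acid series. Epimerisation at C4 then leads to the 3,4-trans/4,5-cis isomer and not to A4, so A4 would need a Z-locked (lactone-tethered) dienophile under forcing conditions with no reliable enantiocontrol. The route also carries five more MOM groups and ends with acidic deprotection of the ketone flanked by two ortho-phenols, where ketalisation threatens. It is longer and leaves the central stereochemical problem unsolved.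

Alternative 3: Cut the C3–C5(benzofuran) bond. This would be a Friedel–Crafts-type allylic arylation of moracin M A6 by the allyl cation from tertiary allylic alcohol A5, with attack anti to the C4 acyl group setting C3/C4 trans (the logic of aryl-menthene terpenophenol syntheses). A5 still contains the C4/C5 pair and would itself need an asymmetric cycloaddition of 10, so nothing is simplified. A6 has more nucleophilic positions (C2′/C4′ of the resorcinol ring, C7, C3) than the wanted C5. The ionising acid would also cyclise the prenyl group onto its phenols and ketalise the ketone. The chosen plan forms this bond as part of the diene, where its position is fixed by the prenyl group of 17.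

Key step: step 11

Assumption: the SMILES is read as the all-trans cyclohexene (3R,4R,5S in the numbering above, the exo adduct of the natural series), and recombinant enzymes of the two classes named in step 11 are taken to be obtainable by heterologous expression of the mulberry genes or close homologues.

## Route

Step 1
Reactants: 1 resorcinol (benzene-1,3-diol)
Product: 2 1,3-bis(methoxymethoxy)benzene
Conditions: NaH (2.4 equiv), DMF, 0 °C; MOMCl (2.4 equiv), 0 °C → rt
Reagents that add atoms: chloromethyl methyl ether (MOMCl), COCCl
Why: Williamson-type O-alkylation of the bis-phenoxide; the MOM ethers serve as directing groups for both later ortho-lithiations and as base-stable protection for the aldol step.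

Step 2
Reactants: 2 1,3-bis(methoxymethoxy)benzene
Product: 4 1,3-bis(methoxymethoxy)-2-(3-methylbut-2-en-1-yl)benzene, via [2,6-bis(methoxymethoxy)phenyl]lithium 3 (not isolated)
Conditions: n-BuLi (1.1 equiv), THF, 0 °C → rt; then prenyl bromide, −78 °C → rt
Reagents that add atoms: 1-bromo-3-methylbut-2-ene (prenyl bromide), CC(C)=CCBr
Why: Directed ortho-metalation at C2, the position flanked and coordinated by both OMOM groups, then SN2 alkylation of aryllithium 3 at the primary carbon of prenyl bromide (the SN2′ path would have to form a quaternary centre).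

Step 3
Reactants: 4 1,3-bis(methoxymethoxy)-2-(3-methylbut-2-en-1-yl)benzene
Product: 6 1-[2,4-bis(methoxymethoxy)-3-(3-methylbut-2-en-1-yl)phenyl]ethan-1-one, via [2,4-bis(methoxymethoxy)-3-(3-methylbut-2-en-1-yl)phenyl]lithium 5 (not isolated)
Conditions: n-BuLi (1.2 equiv), TMEDA, THF, −20 → 0 °C; then MeC(O)N(OMe)Me, −78 °C → rt; H2O
Reagents that add atoms: N-methoxy-N-methylacetamide, CC(=O)N(C)OC
Why: Second directed ortho-metalation at the only remaining kind of position ortho to an OMOM group (C4 and C6 are equivalent), then Weinreb amide acylation, which stops at the ketone because the chelated tetrahedral intermediate survives until work-up.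

Step 4
Reactants: 7 2,4-dihydroxybenzaldehyde
Product: 8 2,4-bis(methoxymethoxy)benzaldehyde
Conditions: NaH (2.4 equiv), DMF, 0 °C; MOMCl (2.4 equiv), 0 °C → rt
Reagents that add atoms: chloromethyl methyl ether (MOMCl), COCCl
Why: Williamson-type O-alkylation; full deprotonation with NaH also alkylates the hydrogen-bonded 2-OH, and the aldehyde has no α-hydrogen to interfere.

Step 5
Reactants: 6 1-[2,4-bis(methoxymethoxy)-3-(3-methylbut-2-en-1-yl)phenyl]ethan-1-one; 8 2,4-bis(methoxymethoxy)benzaldehyde
Product: 9 (2E)-1-[2,4-bis(methoxymethoxy)-3-(3-methylbut-2-en-1-yl)phenyl]-3-[2,4-bis(methoxymethoxy)phenyl]prop-2-en-1-one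
Conditions: KOH, EtOH/H2O, rt
Reagents that add atoms: none
Why: Claisen–Schmidt condensation; the aldehyde cannot enolise, E1cB dehydration gives the thermodynamic E enone, and with all four phenols masked neither phenoxide deactivation nor flavanone closure can occur.

Step 6
Reactants: 9 (2E)-1-[2,4-bis(methoxymethoxy)-3-(3-methylbut-2-en-1-yl)phenyl]-3-[2,4-bis(methoxymethoxy)phenyl]prop-2-en-1-one
Product: 10 morachalcone A, (2E)-1-[2,4-dihydroxy-3-(3-methylbut-2-en-1-yl)phenyl]-3-(2,4-dihydroxyphenyl)prop-2-en-1-one
Conditions: 3 M aq. HCl, MeOH, rt → 40 °C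
Reagents that add atoms: none
Why: Acid-catalysed transacetalisation of the four MOM ethers to methanol, a standard release of prenylated hydroxychalcones; dilute acid and short contact should keep the prenyl group from cyclising onto its neighbouring phenols.

Step 7
Reactants: 11 4-bromoresorcinol (4-bromobenzene-1,3-diol)
Product: 12 4-bromo-6-iodobenzene-1,3-diol
Conditions: NIS (1.0 equiv), MeCN, 0 °C → rt, dark
Reagents that add atoms: N-iodosuccinimide, O=C1CCC(=O)N1I
Why: Electrophilic aromatic iodination; C6 is ortho to one hydroxyl and para to the other and less hindered than C2, as in the usual 4,6-dihalogenation of resorcinol.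

Step 8
Reactants: 12 4-bromo-6-iodobenzene-1,3-diol; 13 1-ethynyl-3,5-dimethoxybenzene
Product: 15 5-bromo-2-(3,5-dimethoxyphenyl)-1-benzofuran-6-ol, via 4-bromo-6-[(3,5-dimethoxyphenyl)ethynyl]benzene-1,3-diol 14 (not isolated)
Conditions: PdCl2(PPh3)2 (3 mol %), CuI (5 mol %), Et3N, DMF, rt → 60 °C, Ar
Reagents that add atoms: none
Why: Sonogashira coupling, chemoselective for C–I over C–Br, then metal-assisted 5-endo-dig hydroalkoxylation of the alkyne by the adjacent hydroxyl to close the furan; the second hydroxyl is para to the alkyne and cannot cyclise, so it becomes the 6-OH next to the retained bromide.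

Step 9
Reactants: 15 5-bromo-2-(3,5-dimethoxyphenyl)-1-benzofuran-6-ol
Product: 16 5-(5-bromo-6-hydroxy-1-benzofuran-2-yl)benzene-1,3-diol
Conditions: BBr3 (5 equiv), CH2Cl2, −78 °C → rt; then H2O
Reagents that add atoms: none
Why: Lewis-acid cleavage of the two aryl methyl ethers, as used for simple arylbenzofuran triols; it is placed before the prenyl group is introduced because BBr3/HBr would destroy a prenyl side chain.

Step 10
Reactants: 16 5-(5-bromo-6-hydroxy-1-benzofuran-2-yl)benzene-1,3-diol
Product: 17 moracin N, 5-[6-hydroxy-5-(3-methylbut-2-en-1-yl)-1-benzofuran-2-yl]benzene-1,3-diol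
Conditions: prenyl-B(pin) (2 equiv), Pd(OAc)2 (3 mol %), α-selective bulky dialkylbiarylphosphine, aq. K3PO4, THF, 40–60 °C, degassed
Reagents that add atoms: 4,4,5,5-tetramethyl-2-(3-methylbut-2-en-1-yl)-1,3,2-dioxaborolane (prenylboronic acid pinacol ester), CC(C)=CCB1OC(C)(C)C(C)(C)O1
Why: Suzuki–Miyaura allylation of an aryl bromide with a prenylboronate; the ligand is chosen so that the first-formed tertiary σ-allyl palladium isomerises through the π-allyl to the primary σ-prenyl species before reductive elimination, giving the linear prenyl group, and aqueous phosphate conditions tolerate the free phenols.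

Step 11
Reactants: 17 moracin N, 5-[6-hydroxy-5-(3-methylbut-2-en-1-yl)-1-benzofuran-2-yl]benzene-1,3-diol; 10 morachalcone A, (2E)-1-[2,4-dihydroxy-3-(3-methylbut-2-en-1-yl)phenyl]-3-(2,4-dihydroxyphenyl)prop-2-en-1-one
Product: 19 [(1R,2R,6S)-6-(2,4-dihydroxyphenyl)-2-[2-(3,5-dihydroxyphenyl)-6-hydroxy-1-benzofuran-5-yl]-4-methylcyclohex-3-en-1-yl][2,4-dihydroxy-3-(3-methylbut-2-en-1-yl)phenyl]methanone, via 5-{6-hydroxy-5-[(1E)-3-methylbuta-1,3-dien-1-yl]-1-benzofuran-2-yl}benzene-1,3-diol 18 (not isolated)
Conditions: FAD-dependent berberine-bridge-enzyme-like prenylarene oxidase, exo-selective FAD-dependent berberine-bridge-enzyme-like intermolecular Diels–Alderase, air, Tris·HCl pH 8.0, 5% DMSO, 35 °C, dark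
Reagents that add atoms: none
Why: A biomimetic oxidase/Diels–Alderase cascade is used. The flavin oxidase removes hydride from the benzylic CH2 of the prenyl group of 17, the ortho 6-OH stabilising the resulting o-quinone-methide-type cation, and loss of a methyl proton gives the (E)-diene 18 while O2 reoxidises the flavin, so 18 is formed at low stationary concentration and never handled. The Diels–Alderase binds s-cis 18 and chalcone 10, whose enone is activated by the 2′-OH···O=C hydrogen bond, and joins C3–C4 and C5–C6 in a concerted, asynchronous intermolecular [4π+2π] cycloaddition that closes the six-membered carbocycle in one event (closest known reaction type: the enzymatic intermolecular Diels–Alder reaction of 2′-hydroxychalcones with dehydroprenyl-2-arylbenzofurans). Regiochemistry is intrinsic: the largest HOMO coefficient of 18 lies on its terminal CH2, reinforced by both the 1-aryl and the 3-methyl substituent, and pairs with the enone β-carbon, which puts the methyl group 1,4 to the acyl group and the benzofuran on C3. C4/C5 trans follows stereospecifically from the E geometry of 10 by suprafacial addition; C3/C4 trans is the exo arrangement imposed by the active site of the exo-selective isoform; and the absolute configuration 3R,4R,5S results from the single chalcone enantioface that the chiral pocket presents to the diene, as in the natural all-trans adducts. The step needs dehydrogenation of the prenyl group of 17 and not that of 10, secured by the oxidase's recognition of the arylbenzofuran or by adding 10 and the cyclase only after 17 is consumed, and it needs exo over endo selectivity, secured by the choice of isoform; the uncatalysed cycloaddition is negligible at 35 °C in dilute buffer and cannot erode enantiopurity. The neutral aqueous medium leaves the seven phenols, the remaining prenyl group and the ketone untouched, so no protecting group is carried into or out of this step.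

## Compound list

1 | resorcinol (benzene-1,3-diol) | Oc1cccc(O)c1 | starting material
2 | 1,3-bis(methoxymethoxy)benzene | COCOc1cccc(OCOC)c1 | intermediate
3 | [2,6-bis(methoxymethoxy)phenyl]lithium | [Li]c1c(OCOC)cccc1OCOC | intermediate (not isolated)
4 | 1,3-bis(methoxymethoxy)-2-(3-methylbut-2-en-1-yl)benzene | COCOc1cccc(OCOC)c1CC=C(C)C | intermediate
5 | [2,4-bis(methoxymethoxy)-3-(3-methylbut-2-en-1-yl)phenyl]lithium | [Li]c1ccc(OCOC)c(CC=C(C)C)c1OCOC | intermediate (not isolated)
6 | 1-[2,4-bis(methoxymethoxy)-3-(3-methylbut-2-en-1-yl)phenyl]ethan-1-one | CC(=O)c1ccc(OCOC)c(CC=C(C)C)c1OCOC | intermediate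
7 | 2,4-dihydroxybenzaldehyde | O=Cc1ccc(O)cc1O | starting material
8 | 2,4-bis(methoxymethoxy)benzaldehyde | COCOc1ccc(C=O)c(OCOC)c1 | intermediate
9 | (2E)-1-[2,4-bis(methoxymethoxy)-3-(3-methylbut-2-en-1-yl)phenyl]-3-[2,4-bis(methoxymethoxy)phenyl]prop-2-en-1-one | COCOc1ccc(/C=C/C(=O)c2ccc(OCOC)c(CC=C(C)C)c2OCOC)c(OCOC)c1 | intermediate
10 | morachalcone A, (2E)-1-[2,4-dihydroxy-3-(3-methylbut-2-en-1-yl)phenyl]-3-(2,4-dihydroxyphenyl)prop-2-en-1-one | CC(C)=CCc1c(O)ccc(C(=O)/C=C/c2ccc(O)cc2O)c1O | intermediate
11 | 4-bromoresorcinol (4-bromobenzene-1,3-diol) | Oc1ccc(Br)c(O)c1 | starting material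
12 | 4-bromo-6-iodobenzene-1,3-diol | Oc1cc(O)c(Br)cc1I | intermediate
13 | 1-ethynyl-3,5-dimethoxybenzene | C#Cc1cc(OC)cc(OC)c1 | starting material
14 | 4-bromo-6-[(3,5-dimethoxyphenyl)ethynyl]benzene-1,3-diol | Oc1cc(O)c(Br)cc1C#Cc1cc(OC)cc(OC)c1 | intermediate (not isolated)
15 | 5-bromo-2-(3,5-dimethoxyphenyl)-1-benzofuran-6-ol | COc1cc(OC)cc(-c2cc3cc(Br)c(O)cc3o2)c1 | intermediate
16 | 5-(5-bromo-6-hydroxy-1-benzofuran-2-yl)benzene-1,3-diol | Oc1cc(O)cc(-c2cc3cc(Br)c(O)cc3o2)c1 | intermediate
17 | moracin N, 5-[6-hydroxy-5-(3-methylbut-2-en-1-yl)-1-benzofuran-2-yl]benzene-1,3-diol | CC(C)=CCc1cc2cc(-c3cc(O)cc(O)c3)oc2cc1O | intermediate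
18 | 5-{6-hydroxy-5-[(1E)-3-methylbuta-1,3-dien-1-yl]-1-benzofuran-2-yl}benzene-1,3-diol | C=C(C)/C=C/c1cc2cc(-c3cc(O)cc(O)c3)oc2cc1O | intermediate (not isolated)
19 | [(1R,2R,6S)-6-(2,4-dihydroxyphenyl)-2-[2-(3,5-dihydroxyphenyl)-6-hydroxy-1-benzofuran-5-yl]-4-methylcyclohex-3-en-1-yl][2,4-dihydroxy-3-(3-methylbut-2-en-1-yl)phenyl]methanone | CC(C)=CCc1c(O)ccc(C(=O)[C@@H]2[C@@H](c3ccc(O)cc3O)CC(C)=C[C@H]2c2cc3cc(-c4cc(O)cc(O)c4)oc3cc2O)c1O | target

## Step count and risk

Total step count: 11. Longest linear sequence: 6 steps (steps 1, 2, 3, 5, 6, 11, from resorcinol 1); the benzofuran branch has 5 steps (steps 7–11) and joins in step 11.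

Step 11 (key step). The oxidase may accept 17 poorly, or may fail to discriminate between the two prenyl groups, so that chalcone 10 is also dehydrogenated and enters chalcone–chalcone cycloadditions. Exo control may also erode with this diene, and 18 may decay by electrocyclisation or polymerisation if the cyclase lags behind the oxidase (a catalase can be added if the peroxide formed harms either enzyme). The fallback replaces the enzymatic dehydrogenation by chemical construction of the diene and keeps only the Diels–Alderase. It sets out from 16: acetylation (Ac2O, pyridine) should give 5-(6-acetoxy-5-bromo-1-benzofuran-2-yl)-1,3-phenylene diacetate F1. Suzuki–Miyaura coupling of F1 with (E)-(3-methylbuta-1,3-dien-1-yl)boronic acid pinacol ester under anhydrous conditions (Pd(dppf)Cl2, K3PO4, dioxane, 70 °C) should give 5-{6-acetoxy-5-[(1E)-3-methylbuta-1,3-dien-1-yl]-1-benzofuran-2-yl}-1,3-phenylene diacetate F2 (the same ester as A2). Brief deacetylation (K2CO3, MeOH, 0 °C, degassed) releases the diene, so the fallback comes back to the route at 18, which is given at once to 10 and the Diels–Alderase alone to reach 19.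

Step 10. Transfer of the prenyl group through its γ-carbon (reverse-prenyl isomer) and slow oxidative addition into the phenoxide-rich aryl bromide, with protodebromination or protodeboronation taking over, are the likely failures. The fallback replaces the palladium coupling by organolithium alkylation and sets out from 16. Protection (NaH, MOMCl, DMF) should give 5-bromo-2-[3,5-bis(methoxymethoxy)phenyl]-6-(methoxymethoxy)-1-benzofuran F3. Bromine–lithium exchange (n-BuLi, THF, −78 °C) gives {2-[3,5-bis(methoxymethoxy)phenyl]-6-(methoxymethoxy)-1-benzofuran-5-yl}lithium F4. Alkylation with prenyl bromide at −78 °C gives 2-[3,5-bis(methoxymethoxy)phenyl]-6-(methoxymethoxy)-5-(3-methylbut-2-en-1-yl)-1-benzofuran F5. Mild HCl/MeOH then removes the three MOM groups, and the fallback comes back to the route at 17.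

Step 3. Lateral metalation at the benzylic, allylic CH2 of the prenyl group, which lies between two coordinating OMOM groups, may compete with ring deprotonation and lead to acylation in the side chain. The fallback fixes the lithiation site with a halogen and sets out from 11. Protection (NaH, MOMCl) should give 1-bromo-2,4-bis(methoxymethoxy)benzene F6. Deprotonation between the two OMOM groups with LiTMP (THF, −78 °C), which does not exchange the bromide, gives [3-bromo-2,6-bis(methoxymethoxy)phenyl]lithium F7. Prenyl bromide then gives 1-bromo-2,4-bis(methoxymethoxy)-3-(3-methylbut-2-en-1-yl)benzene F8. Bromine–lithium exchange on F8 (n-BuLi, THF, −78 °C) generates the aryllithium regiospecifically, so the fallback comes back to the route at 5, which is acylated as in step 3 to 6.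

Step 7. Iodination may go partly to C2 (between the hydroxyls) or run on to a di-iodide, which would spoil the halogen differentiation used in step 8. The fallback gives up the iodine/bromine differentiation for a symmetric substrate and sets out from 11. Bromination (NBS, 1 equiv, MeCN, 0 °C) should give the C2v-symmetric 4,6-dibromobenzene-1,3-diol F9, in which both halides are equivalent. Mono-Sonogashira coupling of excess F9 with 13 (Pd(OAc)2/XPhos, Et3N, MeCN, 80 °C, copper-free) gives the alkynylphenol, so the fallback comes back to the route at 14, which cyclises to 15 as in step 8.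

## Further compounds

F1 | step 11 | 5-(6-acetoxy-5-bromo-1-benzofuran-2-yl)-1,3-phenylene diacetate | CC(=O)Oc1cc(OC(C)=O)cc(-c2cc3cc(Br)c(OC(C)=O)cc3o2)c1
F2 | step 11 | 5-{6-acetoxy-5-[(1E)-3-methylbuta-1,3-dien-1-yl]-1-benzofuran-2-yl}-1,3-phenylene diacetate | C=C(C)/C=C/c1cc2cc(-c3cc(OC(C)=O)cc(OC(C)=O)c3)oc2cc1OC(C)=O
F3 | step 10 | 5-bromo-2-[3,5-bis(methoxymethoxy)phenyl]-6-(methoxymethoxy)-1-benzofuran | COCOc1cc(OCOC)cc(-c2cc3cc(Br)c(OCOC)cc3o2)c1
F4 | step 10 | {2-[3,5-bis(methoxymethoxy)phenyl]-6-(methoxymethoxy)-1-benzofuran-5-yl}lithium | [Li]c1cc2cc(-c3cc(OCOC)cc(OCOC)c3)oc2cc1OCOC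
F5 | step 10 | 2-[3,5-bis(methoxymethoxy)phenyl]-6-(methoxymethoxy)-5-(3-methylbut-2-en-1-yl)-1-benzofuran | CC(C)=CCc1cc2cc(-c3cc(OCOC)cc(OCOC)c3)oc2cc1OCOC
F6 | step 3 | 1-bromo-2,4-bis(methoxymethoxy)benzene | COCOc1ccc(Br)c(OCOC)c1
F7 | step 3 | [3-bromo-2,6-bis(methoxymethoxy)phenyl]lithium | [Li]c1c(OCOC)ccc(Br)c1OCOC
F8 | step 3 | 1-bromo-2,4-bis(methoxymethoxy)-3-(3-methylbut-2-en-1-yl)benzene | COCOc1ccc(Br)c(OCOC)c1CC=C(C)C
F9 | step 7 | 4,6-dibromobenzene-1,3-diol | Oc1cc(O)c(Br)cc1Br
A1 | alternative 1 | 4-[(1E)-3-[4-acetoxy-2-hydroxy-3-(3-methylbut-2-en-1-yl)phenyl]-3-oxoprop-1-en-1-yl]-1,3-phenylene diacetate (triacetate of 10, ketone-ortho OH free) | CC(C)=CCc1c(OC(C)=O)ccc(C(=O)/C=C/c2ccc(OC(C)=O)cc2OC(C)=O)c1O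
A2 | alternative 1 | 5-{6-acetoxy-5-[(1E)-3-methylbuta-1,3-dien-1-yl]-1-benzofuran-2-yl}-1,3-phenylene diacetate (triacetate of 18) | C=C(C)/C=C/c1cc2cc(-c3cc(OC(C)=O)cc(OC(C)=O)c3)oc2cc1OC(C)=O
A3 | alternative 1 | hexa-O-acetyl derivative of 19 with the ketone-ortho OH free, (1R,2R,6S) as in 19 | CC(C)=CCc1c(OC(C)=O)ccc(C(=O)[C@@H]2[C@@H](c3ccc(OC(C)=O)cc3OC(C)=O)CC(C)=C[C@H]2c2cc3cc(-c4cc(OC(C)=O)cc(OC(C)=O)c4)oc3cc2OC(C)=O)c1O
A4 | alternative 2 | (1R,2R,6S)-N-methoxy-N-methyl-6-[2,4-bis(methoxymethoxy)phenyl]-2-{2-[3,5-bis(methoxymethoxy)phenyl]-6-(methoxymethoxy)-1-benzofuran-5-yl}-4-methylcyclohex-3-ene-1-carboxamide | CON(C)C(=O)[C@@H]1[C@@H](c2ccc(OCOC)cc2OCOC)CC(C)=C[C@H]1c1cc2cc(-c3cc(OCOC)cc(OCOC)c3)oc2cc1OCOC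
A5 | alternative 3 | [2,4-dihydroxy-3-(3-methylbut-2-en-1-yl)phenyl][6-(2,4-dihydroxyphenyl)-4-hydroxy-4-methylcyclohex-2-en-1-yl]methanone, acyl and aryl trans and configured as C4/C5 of 19, carbinol centre unassigned | CC(C)=CCc1c(O)ccc(C(=O)[C@@H]2[C@@H](c3ccc(O)cc3O)CC(C)(O)C=C2)c1O
A6 | alternative 3 | moracin M, 5-(6-hydroxy-1-benzofuran-2-yl)benzene-1,3-diol | Oc1cc(O)cc(-c2cc3ccc(O)cc3o2)c1
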